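# Proposed synthesis of 2-(3,4-dimethoxyphenyl)-3-hydroxy-7-(3-methylbut-2-enyloxy)-4H-chromen-4-one (11)

## The problem

Target 11 is a flavonol: a 4H-chromen-4-one (benzo ring A fused to pyranone ring C) with a 3,4-dimethoxyphenyl ring B at C2, a free enolic hydroxyl at C3 and a prenyl (3-methylbut-2-enyl) ether at O7. It has no stereocentre, so the task is one of connectivity, ring A regiochemistry and functional-group compatibility. The only sp3 centre that appears on the way (C3 at the diketone stage) is racemic and enolisable, and becomes sp2 again when ring C closes. Ring A must carry oxygen at C7 only, and O3 and O7 must be told apart, since one ends as a free hydroxyl and the other as the prenyl ether.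

The aryl prenyl ether is the fragile group. Acid ionises it, the more so because the O7 phenol is a good leaving group para to C4=O. Hydrogenation and hydride-abstracting oxidants attack the allyl unit, strong heating starts a Claisen rearrangement, and zerovalent palladium can in principle ionise it. The C3 hydroxyl has to be masked while C3 serves as an enolate carbon, by a group whose removal leaves the prenyl ether alone.

The enabling feature is that C4 is a single carbonyl carbon bridging C4a of ring A and the oxygen-bearing C3, so it can be delivered as carbon monoxide between an aryl iodide and a ketone enolate. O1 sits on C8a, ortho to that new acyl group, so a fluoride that palladium ignores can later be displaced there by the enolate oxygen.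

## Retrosynthesis

**11 from 10 (O3–CH2 bond of a protecting group).** The free 3-hydroxyl is unveiled last from the 2-(trimethylsilyl)ethoxymethyl (SEM) acetal ether 10. This acetal is preferred over a benzyl or 4-methoxybenzyl ether because its cleavage is triggered by fluoride at silicon, which an allyl aryl ether cannot undergo. Hydrogenolysis, quinone oxidation and acid each have a pathway into the prenyl group. An ester at O3 would be cheap to remove but can migrate between the oxygens of the enolates used earlier. The forward step only needs fluoride to fragment the acetal and expel the stabilised 3-oxidochromone.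

**10 from 9 (O1–C8a).** Cutting the aryl–oxygen bond of ring C opens the chromone to the 2-fluoroaryl 1,3-diketone 9. The neighbouring cut at O1–C2 would need an ortho-hydroxyaryl diketone and an acidic cyclodehydration, which the prenyl ether and the acetal would not tolerate, and a free ortho phenol would interfere with the preceding coupling. The forward reaction is an intramolecular nucleophilic aromatic substitution: the enolate oxygen on the dimethoxybenzoyl side attacks the fluorine-bearing carbon, which is activated by the ortho carbonyl. Only a six-membered closure is geometrically possible.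

**9 from 3, 8 and 7 (C4a–C4 and C4–C3).** Both bonds to C4 are cut at once, so C4 becomes carbon monoxide 8, ring A becomes 2-fluoro-1-iodo-4-(3-methylbut-2-enyloxy)benzene 3, and C2, C3 and ring B become the α-alkoxy ketone 7. A two-component Claisen acylation would cut only C4–C3 and would require a 2-fluoro-4-alkoxybenzoic acid derivative as a separate building block; it is kept in reserve. The three-component cut reduces 9 to an aryl iodide one step from a commercial phenol and a ketone two steps from a commercial bromide. The forward reaction must insert CO before the enolate couples, must acylate the enolate at carbon, and must leave the carbon–fluorine bond and the prenyl ether alone. A zerovalent palladium catalyst with a wide-bite-angle diphosphine under a CO atmosphere is the known answer to the first and third demands.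

**3 from 1 and 2 (O7–CH2).** The prenyl ether is cut to 3-fluoro-4-iodophenol 1 and prenyl bromide 2. Placing the prenyl group first avoids a free phenol in the enolate chemistry and avoids a late alkylation that would have to distinguish O7 from O3. The price is that the ether must survive all later steps, which are basic or neutral. The forward step is a Williamson etherification.

**7 from 6, and 6 from 4 through 5 (O–CH2 of the acetal, C–O at the α-carbon).** The acetal ether 7 comes from the α-hydroxy ketone 6, and 6 from 2-bromo-1-(3,4-dimethoxyphenyl)ethanone 4 by displacement with formate and loss of the formyl group from the ester 5. Direct displacement of the bromide by an alkoxide would compete with enolisation and Darzens- or Favorskii-type pathways, so the oxygen is introduced as a non-basic carboxylate and etherified afterwards.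

## Roads not taken

**Alternative 1: ring A by Wolff rearrangement and 6π electrocyclisation.**
- **Cut and key step.** C8–C8a and C6–C7 are cut, so ring A is built onto a finished pyranone. The precursor is 3-(benzyloxy)-6-(diazoacetyl)-2-(3,4-dimethoxyphenyl)-5-vinyl-4H-pyran-4-one A1. On photolysis it would undergo Wolff rearrangement to a dienyl ketene, which closes by 6π electrocyclisation and tautomerises to 3-(benzyloxy)-2-(3,4-dimethoxyphenyl)-7-hydroxy-4H-chromen-4-one A2.
- **Merits.** The 7-oxygen is placed unambiguously by the ketene carbon. No halogenated arene or transition metal is needed. The prenyl group is attached to A2 afterwards, so it never meets palladium; in this respect the road is better than the chosen one.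
- **Weak points.** A1 is a fully substituted pyranone with a vinyl and a diazoacetyl group and would take more steps than the whole chosen route, to build a benzene ring that can be bought with the right substitution. A 3-alkoxy-2-aryl-4-pyranone is itself photoactive, since the excited carbonyl can abstract hydrogen from the O–CH2 group. After prenylation the benzyl ether of A2 could only be removed by hydrogenolysis or Lewis acid, both of which attack the prenyl ether.
- **Comparison.** The chosen plan sets against the late prenylation a six-step route from commercial arenes and an O3 protecting group removed by fluoride.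

**Alternative 2: ring A from a fused 2-pyrone by Diels–Alder reaction.**
- **Cut and key step.** C5–C6 and C7–C8 are cut. 2-(3,4-Dimethoxyphenyl)-3-[(4-methoxybenzyl)oxy]-4H,7H-pyrano[4,3-b]pyran-4,7-dione A3 would react with 1,1-bis(trimethylsilyloxy)ethene A4. The bridged adduct aromatises by decarboxylation and loss of one silyloxy group to 2-(3,4-dimethoxyphenyl)-3-[(4-methoxybenzyl)oxy]-7-(trimethylsilyloxy)-4H-chromen-4-one A5.
- **Merits.** Polarity matching between the nucleophilic CH2 of A4 and the oxygen-bearing diene terminus of A3 fixes the regiochemistry, and aromatisation is irreversible. The silyl ether falls off on work-up to give the phenol for prenylation. No CO or palladium is needed, which is a practical advantage over the chosen plan.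
- **Weak points.** A3 is not a commercial compound, and its synthesis alone would exceed the length of the chosen route. A4 is moisture-sensitive, and 2-pyrone cycloadditions usually need prolonged heating. The endgame still has to remove a 4-methoxybenzyl ether by oxidation or acid next to a prenyl ether, or else prenylate O7 selectively in the presence of a free O3 hydroxyl.
- **Comparison.** The chosen plan answers with a commercial ring A and an orthogonal O3 group.

**Alternative 3: ring C closed at O1–C8a by nucleophilic aromatic substitution as the central step.**
- **Cut and key step.** Only O1–C8a is cut. The enolate of 2-[1-(3,4-dimethoxyphenyl)-3-(2-fluoro-4-(3-methylbut-2-enyloxy)phenyl)-1,3-dioxopropan-2-yl] benzoate A6 would displace the ortho fluoride to give 2-(3,4-dimethoxyphenyl)-4-oxo-7-(3-methylbut-2-enyloxy)-4H-chromen-3-yl benzoate A7.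
- **Merits.** This is the same ring closure as step 5 of the chosen plan, so on that point the two roads are equal. The benzoate of A7 would come off by mild methanolysis, which is as safe for the prenyl ether as fluoride and cheaper. No gas handling is needed.
- **Weak points.** A6 has three aroyl groups around one O–C unit. Under carbonate in a dipolar aprotic solvent the enolate oxygen can attack the benzoate through a five-membered cyclic intermediate and exchange acyl groups, which would scramble which aryl group ends at C2. Retro-Claisen cleavage is a second exit. Making A6 needs either α-benzoyloxylation of a preformed diketone or acylation of an α-benzoyloxy ketone enolate, which is open to the same migration.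
- **Comparison.** The chosen plan sets against the simpler reagents an ether at O3 that cannot migrate and a diketone assembled in one convergent step from an aryl iodide, CO and a ketone.

Key step: step 4

Remark on the chemistry: 1 and 4 are taken as purchasable, and the O3 hydroxyl is carried as its SEM ether rather than a benzyl-type ether so that the final unmasking is mechanistically unable to touch the prenyl ether.

## Route

Step 1
Reactants: 1 3-fluoro-4-iodophenol; 2 prenyl bromide (1-bromo-3-methylbut-2-ene)
Product: 3 2-fluoro-1-iodo-4-(3-methylbut-2-enyloxy)benzene
Conditions: K2CO3, acetone, reflux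
Reagents that add atoms: none
Why: Williamson ether synthesis; the phenoxide (acidified by the halogens) displaces the primary allylic bromide by SN2 at the unsubstituted terminus, and the aryl halides are inert to carbonate.

Step 2
Reactants: 4 2-bromo-1-(3,4-dimethoxyphenyl)ethanone
Product: 6 1-(3,4-dimethoxyphenyl)-2-hydroxyethanone, via formate ester 5 (not isolated)
Conditions: HCO2Na, EtOH–H2O, reflux
Reagents that add atoms: sodium formate, [Na+].[O-]C=O
Why: SN2 displacement of the phenacyl bromide by the non-basic formate ion, followed by solvolysis of the labile formate ester in the aqueous medium; this classical route to α-hydroxy aryl ketones avoids the enolate side reactions of hydroxide.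

Step 3
Reactants: 6 1-(3,4-dimethoxyphenyl)-2-hydroxyethanone
Product: 7 1-(3,4-dimethoxyphenyl)-2-{[2-(trimethylsilyl)ethoxy]methoxy}ethanone
Conditions: SEMCl, iPr2NEt, CH2Cl2, 0 °C to rt
Reagents that add atoms: 2-(trimethylsilyl)ethoxymethyl chloride (SEMCl), ClCOCC[Si](C)(C)C
Why: Standard O-alkylation of an alcohol by an α-chloro ether with a hindered amine as acid scavenger; the amine is too weak to enolise the ketone and the acetal formed is stable to the strong base of step 4.

Step 4
Reactants: 3 2-fluoro-1-iodo-4-(3-methylbut-2-enyloxy)benzene; 7 1-(3,4-dimethoxyphenyl)-2-{[2-(trimethylsilyl)ethoxy]methoxy}ethanone; 8 carbon monoxide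
Product: 9 1-(3,4-dimethoxyphenyl)-3-[2-fluoro-4-(3-methylbut-2-enyloxy)phenyl]-2-{[2-(trimethylsilyl)ethoxy]methoxy}propane-1,3-dione (racemic, enolisable)
Conditions: 7 (2 equiv), NaN(SiMe3)2 (2 equiv), THF, −78 to 0 °C; then 3, Pd(dba)2 (5 mol %), Xantphos (5 mol %), CO (1 atm), THF, 70 °C; aq. NH4Cl
Reagents that add atoms: none
Why: Carbonylative α-arylation of a ketone: zerovalent palladium–Xantphos inserts into the carbon–iodine bond of 3, CO inserts to give the aroyl complex of divalent palladium (C4a–C4), the sodium enolate of 7 replaces iodide, and reductive elimination forms C4–C3. The closest known reaction is the carbonylative α-arylation of aryl ketones, including α-substituted ones, with aryl iodides to give 1,3-diketones; the α-oxygen of 7 only makes the enolate easier to form. No ring closes here; the ortho fluoride is carried through for step 5. The new sp3 centre between the two carbonyls is formed racemic, is deprotonated at once by the second equivalent of enolate and becomes sp2 in step 5, so it needs no control. The step must be carbonylative and not a direct arylation (secured by the CO atmosphere and the wide bite angle of Xantphos, which favours acyl formation and acyl–carbon reductive elimination), must acylate at carbon (any enol ester is returned to the stabilised diketonate by enolate-mediated acyl transfer), and must react at carbon–iodine only (the carbon–fluorine bond is inert to zerovalent palladium and the trisubstituted prenyl ether ionises far more slowly than the iodide adds). Pre-forming the enolate with one equivalent of amide per ketone leaves no free silylamide to intercept the aroyl complex; the equivalent of 7 regenerated by proton transfer is recovered.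

Step 5
Reactants: 9 1-(3,4-dimethoxyphenyl)-3-[2-fluoro-4-(3-methylbut-2-enyloxy)phenyl]-2-{[2-(trimethylsilyl)ethoxy]methoxy}propane-1,3-dione
Product: 10 2-(3,4-dimethoxyphenyl)-7-(3-methylbut-2-enyloxy)-3-{[2-(trimethylsilyl)ethoxy]methoxy}-4H-chromen-4-one
Conditions: K2CO3, DMF, 90 °C
Reagents that add atoms: none
Why: Intramolecular nucleophilic aromatic substitution (addition–elimination), well known for 1-(2-fluoroaryl)-1,3-diketones: the enolate oxygen on the dimethoxybenzoyl side adds to the fluorine-bearing carbon ortho to the other carbonyl in a six-membered closure and fluoride leaves. The temperature is far below that of an aryl prenyl ether Claisen rearrangement.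

Step 6
Reactants: 10 2-(3,4-dimethoxyphenyl)-7-(3-methylbut-2-enyloxy)-3-{[2-(trimethylsilyl)ethoxy]methoxy}-4H-chromen-4-one
Product: 11 2-(3,4-dimethoxyphenyl)-3-hydroxy-7-(3-methylbut-2-enyloxy)-4H-chromen-4-one
Conditions: Bu4NF, THF, 50 °C; aq. NH4Cl
Reagents that add atoms: none
Why: Fluoride-induced fragmentation of an aryl-type SEM ether: attack at silicon releases ethene and formaldehyde and expels the 3-oxidochromone, a stabilised leaving group that is protonated on work-up. The prenyl ether, methyl ethers and chromone have no pathway with fluoride.

## Compound list

1 | 3-fluoro-4-iodophenol | Oc1ccc(I)c(F)c1 | starting material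
2 | prenyl bromide (1-bromo-3-methylbut-2-ene) | CC(C)=CCBr | starting material
3 | 2-fluoro-1-iodo-4-(3-methylbut-2-enyloxy)benzene | CC(C)=CCOc1ccc(I)c(F)c1 | intermediate
4 | 2-bromo-1-(3,4-dimethoxyphenyl)ethanone | COc1ccc(C(=O)CBr)cc1OC | starting material
5 | 2-(3,4-dimethoxyphenyl)-2-oxoethyl formate | COc1ccc(C(=O)COC=O)cc1OC | intermediate
6 | 1-(3,4-dimethoxyphenyl)-2-hydroxyethanone | COc1ccc(C(=O)CO)cc1OC | intermediate
7 | 1-(3,4-dimethoxyphenyl)-2-{[2-(trimethylsilyl)ethoxy]methoxy}ethanone | COc1ccc(C(=O)COCOCC[Si](C)(C)C)cc1OC | intermediate
8 | carbon monoxide | [C-]#[O+] | starting material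
9 | 1-(3,4-dimethoxyphenyl)-3-[2-fluoro-4-(3-methylbut-2-enyloxy)phenyl]-2-{[2-(trimethylsilyl)ethoxy]methoxy}propane-1,3-dione (racemic) | CC(C)=CCOc1ccc(C(=O)C(OCOCC[Si](C)(C)C)C(=O)c2ccc(OC)c(OC)c2)c(F)c1 | intermediate
10 | 2-(3,4-dimethoxyphenyl)-7-(3-methylbut-2-enyloxy)-3-{[2-(trimethylsilyl)ethoxy]methoxy}-4H-chromen-4-one | COc1ccc(-c2oc3cc(OCC=C(C)C)ccc3c(=O)c2OCOCC[Si](C)(C)C)cc1OC | intermediate
11 | 2-(3,4-dimethoxyphenyl)-3-hydroxy-7-(3-methylbut-2-enyloxy)-4H-chromen-4-one | COc1ccc(-c2oc3cc(OCC=C(C)C)ccc3c(=O)c2O)cc1OC | target

## Step count and least certain steps

Total: 6 steps. Longest linear sequence: 5 steps (4 to 11 through steps 2, 3, 4, 5 and 6). The arene branch (step 1) joins at step 4.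

**Step 4 (key step).** Three things may go wrong.
- CO insertion at the ortho-fluoro aryl palladium intermediate may be slow relative to enolate capture, giving direct α-arylation or reduction of the iodide.
- Coupling at the hindered, oxygen-substituted enolate carbon may be slow, leaving the aroyl complex to be consumed in other ways.
- Zerovalent palladium may ionise the aryl prenyl ether, which becomes a better leaving group once it is para to the new ketone, and transfer the prenyl group to the soft diketonate.

Fallback: the same diketone is reached without palladium or CO by a crossed Claisen condensation. Methyl 2-fluoro-4-hydroxybenzoate F1 is prenylated with 2 (K2CO3, acetone) to methyl 2-fluoro-4-(3-methylbut-2-enyloxy)benzoate F2. The lithium enolate of 7 (LiN(SiMe3)2, THF, −78 °C to rt) is then acylated by F2, and deprotonation of the product drives the condensation. This sets out from 7 and rejoins the route at 9.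

**Step 5.** The displacement may be sluggish, because the only activation of the fluoride is an ortho carbonyl that is part of an enolate and is further weakened by the para alkoxy group. Forcing conditions invite retro-Claisen cleavage of the 2-alkoxy-1,3-diketone by carbonate and traces of water. Partial loss of the acetal under the liberated fluoride after ring closure would be harmless, since it leads to 11.

Fallback: the aryl–oxygen bond is made by copper catalysis on a bromide instead.
- Methyl 2-bromo-4-hydroxybenzoate F3 is prenylated with 2 to methyl 2-bromo-4-(3-methylbut-2-enyloxy)benzoate F4.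
- Claisen condensation of F4 with the lithium enolate of 7 gives 1-[2-bromo-4-(3-methylbut-2-enyloxy)phenyl]-3-(3,4-dimethoxyphenyl)-2-{[2-(trimethylsilyl)ethoxy]methoxy}propane-1,3-dione F5.
- CuI with 1,10-phenanthroline and K2CO3 in DMF closes O1–C8a by Ullmann-type intramolecular O-arylation.

The bromo compound is deliberately not taken through the palladium step. This sets out from 7 and rejoins the route at 10.

**Step 6.** The fragmentation may stall, because an acetal on a vinylogous ester oxygen is less reactive than expected toward fluoride. Prolonged exposure of the product anion to the basic fluoride medium may also cause oxidative degradation of the flavonolate if air is admitted.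

Fallback: the O3 group is changed to one cleaved oxidatively.
- From 6, 4-methoxybenzyl 2,2,2-trichloroacetimidate with catalytic camphorsulfonic acid gives 1-(3,4-dimethoxyphenyl)-2-[(4-methoxybenzyl)oxy]ethanone F6.
- The conditions of step 4 with 3 and 8 give 1-(3,4-dimethoxyphenyl)-3-[2-fluoro-4-(3-methylbut-2-enyloxy)phenyl]-2-[(4-methoxybenzyl)oxy]propane-1,3-dione F7.
- K2CO3 in DMF gives 2-(3,4-dimethoxyphenyl)-3-[(4-methoxybenzyl)oxy]-7-(3-methylbut-2-enyloxy)-4H-chromen-4-one F8.
- DDQ in CH2Cl2 with pH 7 buffer at 0 °C removes the benzyl-type ether.

This road is held in reserve because the oxidant must discriminate between the 4-methoxybenzyl group and the allylic O–CH2 of the prenyl ether, which is only partly protected by conjugation of O7 to C4=O. It sets out from 6 and rejoins the route at 11.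

## Further compounds

F1 | step 4 | methyl 2-fluoro-4-hydroxybenzoate | COC(=O)c1ccc(O)cc1F
F2 | step 4 | methyl 2-fluoro-4-(3-methylbut-2-enyloxy)benzoate | COC(=O)c1ccc(OCC=C(C)C)cc1F
F3 | step 5 | methyl 2-bromo-4-hydroxybenzoate | COC(=O)c1ccc(O)cc1Br
F4 | step 5 | methyl 2-bromo-4-(3-methylbut-2-enyloxy)benzoate | COC(=O)c1ccc(OCC=C(C)C)cc1Br
F5 | step 5 | 1-[2-bromo-4-(3-methylbut-2-enyloxy)phenyl]-3-(3,4-dimethoxyphenyl)-2-{[2-(trimethylsilyl)ethoxy]methoxy}propane-1,3-dione | CC(C)=CCOc1ccc(C(=O)C(OCOCC[Si](C)(C)C)C(=O)c2ccc(OC)c(OC)c2)c(Br)c1
F6 | step 6 | 1-(3,4-dimethoxyphenyl)-2-[(4-methoxybenzyl)oxy]ethanone | COc1ccc(COCC(=O)c2ccc(OC)c(OC)c2)cc1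
F7 | step 6 | 1-(3,4-dimethoxyphenyl)-3-[2-fluoro-4-(3-methylbut-2-enyloxy)phenyl]-2-[(4-methoxybenzyl)oxy]propane-1,3-dione | CC(C)=CCOc1ccc(C(=O)C(OCc2ccc(OC)cc2)C(=O)c2ccc(OC)c(OC)c2)c(F)c1
F8 | step 6 | 2-(3,4-dimethoxyphenyl)-3-[(4-methoxybenzyl)oxy]-7-(3-methylbut-2-enyloxy)-4H-chromen-4-one | COc1ccc(-c2oc3cc(OCC=C(C)C)ccc3c(=O)c2OCc2ccc(OC)cc2)cc1OC
A1 | alternative 1 | 3-(benzyloxy)-6-(diazoacetyl)-2-(3,4-dimethoxyphenyl)-5-vinyl-4H-pyran-4-one | COc1ccc(-c2oc(C(=O)C=[N+]=[N-])c(C=C)c(=O)c2OCc2ccccc2)cc1OC
A2 | alternative 1 | 3-(benzyloxy)-2-(3,4-dimethoxyphenyl)-7-hydroxy-4H-chromen-4-one | COc1ccc(-c2oc3cc(O)ccc3c(=O)c2OCc2ccccc2)cc1OC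
A3 | alternative 2 | 2-(3,4-dimethoxyphenyl)-3-[(4-methoxybenzyl)oxy]-4H,7H-pyrano[4,3-b]pyran-4,7-dione | COc1ccc(-c2oc3cc(=O)occ3c(=O)c2OCc2ccc(OC)cc2)cc1OC
A4 | alternative 2 | 1,1-bis(trimethylsilyloxy)ethene | C=C(O[Si](C)(C)C)O[Si](C)(C)C
A5 | alternative 2 | 2-(3,4-dimethoxyphenyl)-3-[(4-methoxybenzyl)oxy]-7-(trimethylsilyloxy)-4H-chromen-4-one | COc1ccc(-c2oc3cc(O[Si](C)(C)C)ccc3c(=O)c2OCc2ccc(OC)cc2)cc1OC
A6 | alternative 3 | 1-(3,4-dimethoxyphenyl)-3-[2-fluoro-4-(3-methylbut-2-enyloxy)phenyl]-1,3-dioxopropan-2-yl benzoate | CC(C)=CCOc1ccc(C(=O)C(OC(=O)c2ccccc2)C(=O)c2ccc(OC)c(OC)c2)c(F)c1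
A7 | alternative 3 | 2-(3,4-dimethoxyphenyl)-4-oxo-7-(3-methylbut-2-enyloxy)-4H-chromen-3-yl benzoate | COc1ccc(-c2oc3cc(OCC=C(C)C)ccc3c(=O)c2OC(=O)c2ccccc2)cc1OC
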